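**Retrosynthetic overview**

1. Key disconnection: the bond between the olefinic CH of the (E)-C(CH3)=CH unit and the chain CH2 next to it. It is made in one pot from three components: the terminal alkyne of the C13 left half, AlMe3 (which supplies the vinylic methyl) and a primary alkyl bromide carrying the whole C11 right half (Zr-catalysed methylalumination, Al-to-Zn transmetalation, Pd-catalysed alkyl–alkenyl Negishi coupling).
2. Enabling features: (i) the trisubstituted olefin, whose fully substituted carbon bears CH3 and whose CH carbon bears the chain CH2, is the imprint of syn methylmetalation of a terminal alkyne; (ii) in the second olefin the CH2OH carbon and the CH2–CH(O) arm are cis, so the atoms O–CH(furyl)–CH2–CH=C–C(=O) can be closed as a 5,6-dihydro-2H-pyran-2-one ring. This temporary ring locks the Z geometry, masks both hydroxyls (CH2OH at the acid level) and gives an electrophile that tolerates the organometallic union.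
3. Second disconnection: the dihydropyranone olefin by ring-closing metathesis of the 2-methylenebutanoate ester of (R)-1-(furan-3-yl)but-3-en-1-ol. The (R)-carbinol, the only stereocentre, comes from asymmetric allylboration of furan-3-carbaldehyde.
4. Third disconnection: the butenolide from the furan (singlet oxygen, then NaBH4) as the last operation, after i-Bu2AlH has opened the lactone to the Z-diol.
5. Ring order: cyclohexene and furan rings are bought; the dihydropyranone ring is closed in step 5 and opened again in step 8; the butenolide ring is formed last (steps 9 and 10) from the furan ring.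

Key step: step 7

Assumption: the allylborane made from (+)-Ipc2BOMe (the antipode derived from (−)-α-pinene) is taken to deliver allyl to the Re face of furan-3-carbaldehyde, as it does with benzaldehyde, which gives the (R)-carbinol; furyl and butenolide carbons both rank above the chain CH2, so (R) is kept to the target.

**Route**

Step 1
Reactants: 1 4-(2,6,6-trimethylcyclohex-1-en-1-yl)butan-2-one (dihydro-β-ionone)
Product: 3 2-(but-3-yn-1-yl)-1,3,3-trimethylcyclohex-1-ene, via enol phosphate 2 (not isolated)
Conditions: LiN(i-Pr)2, THF, −78 °C; ClP(O)(OEt)2, −78 °C to rt; LiN(i-Pr)2 (2.3 equiv), −78 °C to rt; H2O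
Reagents that add atoms: none
Why: Kinetic deprotonation on the CH3 side and O-phosphorylation should give the terminal enol phosphate, which loses diethyl phosphate by base-induced elimination to the acetylide (methyl ketone to terminal alkyne via the enol phosphate), the tetrasubstituted ring olefin being inert.

Step 2
Reactants: 4 furan-3-carbaldehyde
Product: 6 (R)-1-(furan-3-yl)but-3-en-1-ol, via borinate 5 (not isolated)
Conditions: (+)-Ipc2BOMe, CH2=CHCH2MgBr, Et2O, 0 °C to rt; 4, −78 °C; NaOH, H2O2, rt
Reagents that add atoms: allylmagnesium bromide, C=CC[Mg]Br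
Why: Brown allylation through a chair-like six-membered transition state, in which the isopinocampheyl groups from (−)-α-pinene direct allyl to the Re face of the aldehyde, should set the (R)-carbinol, and oxidative work-up frees the alcohol from the borinate.

Step 3
Reactants: 7 3-methylenedihydrofuran-2(3H)-one (α-methylene-γ-butyrolactone)
Product: 10 4-[(tert-butyldimethylsilyl)oxy]-2-methylenebutanoic acid, via sodium carboxylate 8 (not isolated), via bis-silyl compound 9 (not isolated)
Conditions: NaOH, H2O, rt, then evaporation; t-BuMe2SiCl, imidazole, DMF, rt; K2CO3, MeOH/THF/H2O, rt; citric acid to pH 4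
Reagents that add atoms: sodium hydroxide, [Na+].[OH-]; tert-butyldimethylsilyl chloride, C[Si](C)(Cl)C(C)(C)C
Why: Saponification opens the lactone at the acyl–oxygen bond, both oxygens are silylated and only the labile silyl ester is cleaved by K2CO3/methanol, a standard route from a lactone to a silyloxy acid.

Step 4
Reactants: 6 (R)-1-(furan-3-yl)but-3-en-1-ol; 10 4-[(tert-butyldimethylsilyl)oxy]-2-methylenebutanoic acid
Product: 11 (R)-1-(furan-3-yl)but-3-en-1-yl 4-[(tert-butyldimethylsilyl)oxy]-2-methylenebutanoate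
Conditions: DCC, DMAP (cat.), CH2Cl2, 0 °C to rt
Reagents that add atoms: none
Why: Steglich esterification acylates the secondary alcohol through the acylpyridinium species without touching the C–O bond of the carbinol, so the (R)-centre is retained.

Step 5
Reactants: 11 (R)-1-(furan-3-yl)but-3-en-1-yl 4-[(tert-butyldimethylsilyl)oxy]-2-methylenebutanoate
Product: 12 (R)-3-{2-[(tert-butyldimethylsilyl)oxy]ethyl}-6-(furan-3-yl)-5,6-dihydro-2H-pyran-2-one
Conditions: second-generation Grubbs catalyst (H2IMes)(PCy3)Cl2Ru=CHPh (5 mol%), CH2Cl2 (dilute), 40 °C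
Reagents that add atoms: none
Why: Ring-closing metathesis between the terminal olefin and the 1,1-disubstituted acrylate olefin should close the six-membered unsaturated lactone with loss of ethylene, and the ring forces the carbonyl carbon and the ring CH2 cis on the new trisubstituted olefin.

Step 6
Reactants: 12 (R)-3-{2-[(tert-butyldimethylsilyl)oxy]ethyl}-6-(furan-3-yl)-5,6-dihydro-2H-pyran-2-one
Product: 13 (R)-3-(2-bromoethyl)-6-(furan-3-yl)-5,6-dihydro-2H-pyran-2-one
Conditions: Ph3PBr2, CH2Cl2, 0 °C to rt
Reagents that add atoms: dibromotriphenylphosphorane, BrP(Br)(c1ccccc1)(c1ccccc1)c1ccccc1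
Why: Dibromotriphenylphosphorane should convert the primary silyl ether directly into the bromide through an alkoxyphosphonium bromide that collapses by SN2 attack (Appel-type deoxybromination), so the free 2-hydroxyethyl lactone, which could translactonise, is never formed.

Step 7
Reactants: 3 2-(but-3-yn-1-yl)-1,3,3-trimethylcyclohex-1-ene; 13 (R)-3-(2-bromoethyl)-6-(furan-3-yl)-5,6-dihydro-2H-pyran-2-one
Product: 16 (R)-6-(furan-3-yl)-3-[(E)-4-methyl-6-(2,6,6-trimethylcyclohex-1-en-1-yl)hex-3-en-1-yl]-5,6-dihydro-2H-pyran-2-one, via alkenylalane 14 (not isolated), via alkenylzinc chloride 15 (not isolated)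
Conditions: 3, AlMe3, Cp2ZrCl2 (cat.), CH2Cl2, rt; volatiles removed in vacuo; ZnCl2, THF, 0 °C; 13, Pd2(dba)3 (cat.), P(c-C5H9)3 (cat.), N-methylimidazole, THF/NMP, 80 °C
Reagents that add atoms: trimethylaluminium, C[Al](C)C
Why: Methylzirconocene generated from Cp2ZrCl2 and AlMe3 adds Me–Zr syn across the terminal alkyne of 3 with the methyl on the internal carbon and hands the alkenyl group to aluminium (14); ZnCl2 then moves it to zinc (15), zerovalent palladium carrying the bulky electron-rich tricyclopentylphosphine inserts into the primary C–Br bond of 13 by an SN2-type oxidative addition, and transmetalation followed by reductive elimination forms the bond between the olefinic CH and the chain CH2 with retention of olefin geometry. The closest known reaction types are the zirconium-catalysed carboalumination of terminal alkynes telescoped with zinc-assisted palladium cross-coupling, and the Negishi coupling of unactivated primary alkyl halides with alkenylzinc halides under Pd2(dba)3/trialkylphosphine/N-methylimidazole. No ring is closed and no stereocentre is created; the E geometry of the new trisubstituted olefin follows from the syn carbometalation, and the (R)-centre at C6 of the lactone is remote and untouched. The step needs regioselective methylmetalation (secured by the unhindered terminal alkyne, the tetrasubstituted ring olefin being inert), transfer of the sp2 group in preference to the methyl groups on aluminium, and coupling faster than beta-hydride elimination (secured by the trialkylphosphine ligand). Organozinc and organoaluminium species should not add to the enoate, the lactone carbonyl or the furan under these conditions, and the lactone ring keeps the second olefin locked in its Z geometry.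

Step 8
Reactants: 16 (R)-6-(furan-3-yl)-3-[(E)-4-methyl-6-(2,6,6-trimethylcyclohex-1-en-1-yl)hex-3-en-1-yl]-5,6-dihydro-2H-pyran-2-one
Product: 18 (1R,3Z,7E)-1-(furan-3-yl)-4-(hydroxymethyl)-8-methyl-10-(2,6,6-trimethylcyclohex-1-en-1-yl)deca-3,7-dien-1-ol, via lactol 17 (not isolated)
Conditions: i-Bu2AlH (4 equiv), CH2Cl2, −78 °C to rt; aq. KNaC4H4O6 (potassium sodium tartrate)
Reagents that add atoms: none
Why: i-Bu2AlH reduces the unsaturated lactone in the 1,2-sense to the lactol aluminate, which opens to the enal and is reduced again, so the diol should appear with the Z geometry inherited from the ring and the carbinol centre untouched.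

Step 9
Reactants: 18 (1R,3Z,7E)-1-(furan-3-yl)-4-(hydroxymethyl)-8-methyl-10-(2,6,6-trimethylcyclohex-1-en-1-yl)deca-3,7-dien-1-ol
Product: 20 5-hydroxy-4-[(1R,3Z,7E)-1-hydroxy-4-(hydroxymethyl)-8-methyl-10-(2,6,6-trimethylcyclohex-1-en-1-yl)deca-3,7-dien-1-yl]furan-2(5H)-one, via endoperoxide 19 (not isolated)
Conditions: O2, hν (visible light), 5,10,15,20-tetraphenylporphyrin (cat.), i-Pr2NEt, CH2Cl2, −78 °C
Reagents that add atoms: oxygen, O=O
Why: Singlet oxygen adds [4+2] to the furan, the most electron-rich diene in the molecule at −78 °C, and the hindered amine removes the less hindered bridgehead hydrogen remote from the side chain (Kornblum–DeLaMare fragmentation), so the carbonyl should form at that carbon and the hydroxyl next to the substituted carbon.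

Step 10
Reactants: 20 5-hydroxy-4-[(1R,3Z,7E)-1-hydroxy-4-(hydroxymethyl)-8-methyl-10-(2,6,6-trimethylcyclohex-1-en-1-yl)deca-3,7-dien-1-yl]furan-2(5H)-one
Product: 22 4-[(1R,3Z,7E)-1-hydroxy-4-(hydroxymethyl)-8-methyl-10-(2,6,6-trimethylcyclohex-1-en-1-yl)deca-3,7-dien-1-yl]furan-2(5H)-one, via hydroxy acid 21 (not isolated)
Conditions: NaBH4, EtOH, 0 °C; then 1 M HCl to pH 3, rt
Reagents that add atoms: none
Why: NaBH4 reduces the ring-opened formyl-acrylate form of the hydroxybutenolide to the hydroxy carboxylate, and on acidification only the new CH2OH, which is cis to the carboxyl, can close the five-membered lactone, so the 4-substituted butenolide should result with the secondary carbinol untouched.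

**Compound list**

1 | 4-(2,6,6-trimethylcyclohex-1-en-1-yl)butan-2-one (dihydro-β-ionone) | CC(=O)CCC1=C(C)CCCC1(C)C | starting material
2 | diethyl 4-(2,6,6-trimethylcyclohex-1-en-1-yl)but-1-en-2-yl phosphate | C=C(CCC1=C(C)CCCC1(C)C)OP(=O)(OCC)OCC | intermediate
3 | 2-(but-3-yn-1-yl)-1,3,3-trimethylcyclohex-1-ene | C#CCCC1=C(C)CCCC1(C)C | intermediate
4 | furan-3-carbaldehyde | O=Cc1ccoc1 | starting material
5 | (R)-1-(furan-3-yl)but-3-en-1-yl diisopinocampheylborinate | C=CC[C@@H](OB([C@H]1C[C@H]2C[C@@H]([C@@H]1C)C2(C)C)[C@H]1C[C@H]2C[C@@H]([C@@H]1C)C2(C)C)c1ccoc1 | intermediate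
6 | (R)-1-(furan-3-yl)but-3-en-1-ol | C=CC[C@@H](O)c1ccoc1 | intermediate
7 | 3-methylenedihydrofuran-2(3H)-one (α-methylene-γ-butyrolactone) | C=C1CCOC1=O | starting material
8 | sodium 4-hydroxy-2-methylenebutanoate | C=C(CCO)C(=O)[O-].[Na+] | intermediate
9 | tert-butyldimethylsilyl 4-[(tert-butyldimethylsilyl)oxy]-2-methylenebutanoate | C=C(CCO[Si](C)(C)C(C)(C)C)C(=O)O[Si](C)(C)C(C)(C)C | intermediate
10 | 4-[(tert-butyldimethylsilyl)oxy]-2-methylenebutanoic acid | C=C(CCO[Si](C)(C)C(C)(C)C)C(=O)O | intermediate
11 | (R)-1-(furan-3-yl)but-3-en-1-yl 4-[(tert-butyldimethylsilyl)oxy]-2-methylenebutanoate | C=CC[C@@H](OC(=O)C(=C)CCO[Si](C)(C)C(C)(C)C)c1ccoc1 | intermediate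
12 | (R)-3-{2-[(tert-butyldimethylsilyl)oxy]ethyl}-6-(furan-3-yl)-5,6-dihydro-2H-pyran-2-one | O=C1O[C@@H](c2ccoc2)CC=C1CCO[Si](C)(C)C(C)(C)C | intermediate
13 | (R)-3-(2-bromoethyl)-6-(furan-3-yl)-5,6-dihydro-2H-pyran-2-one | O=C1O[C@@H](c2ccoc2)CC=C1CCBr | intermediate
14 | dimethyl[(E)-2-methyl-4-(2,6,6-trimethylcyclohex-1-en-1-yl)but-1-en-1-yl]aluminium | CC1=C(CC/C(C)=C/[Al](C)C)C(C)(C)CCC1 | intermediate
15 | chloro[(E)-2-methyl-4-(2,6,6-trimethylcyclohex-1-en-1-yl)but-1-en-1-yl]zinc | CC1=C(CC/C(C)=C/[Zn]Cl)C(C)(C)CCC1 | intermediate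
16 | (R)-6-(furan-3-yl)-3-[(E)-4-methyl-6-(2,6,6-trimethylcyclohex-1-en-1-yl)hex-3-en-1-yl]-5,6-dihydro-2H-pyran-2-one | CC1=C(CC/C(C)=C/CCC2=CC[C@H](c3ccoc3)OC2=O)C(C)(C)CCC1 | intermediate
17 | (6R)-6-(furan-3-yl)-3-[(E)-4-methyl-6-(2,6,6-trimethylcyclohex-1-en-1-yl)hex-3-en-1-yl]-5,6-dihydro-2H-pyran-2-ol (lactol; both epimers at C2) | CC1=C(CC/C(C)=C/CCC2=CC[C@H](c3ccoc3)OC2O)C(C)(C)CCC1 | intermediate
18 | (1R,3Z,7E)-1-(furan-3-yl)-4-(hydroxymethyl)-8-methyl-10-(2,6,6-trimethylcyclohex-1-en-1-yl)deca-3,7-dien-1-ol | CC1=C(CC/C(C)=C/CC/C(=C/C[C@@H](O)c2ccoc2)CO)C(C)(C)CCC1 | intermediate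
19 | (1R,3Z,7E)-4-(hydroxymethyl)-8-methyl-1-(2,3,7-trioxabicyclo[2.2.1]hept-5-en-5-yl)-10-(2,6,6-trimethylcyclohex-1-en-1-yl)deca-3,7-dien-1-ol (furan endoperoxide) | CC1=C(CC/C(C)=C/CC/C(=C/C[C@@H](O)C2=CC3OOC2O3)CO)C(C)(C)CCC1 | intermediate
20 | 5-hydroxy-4-[(1R,3Z,7E)-1-hydroxy-4-(hydroxymethyl)-8-methyl-10-(2,6,6-trimethylcyclohex-1-en-1-yl)deca-3,7-dien-1-yl]furan-2(5H)-one (both epimers at C5) | CC1=C(CC/C(C)=C/CC/C(=C/C[C@@H](O)C2=CC(=O)OC2O)CO)C(C)(C)CCC1 | intermediate
21 | (2E,4R,6Z,10E)-4-hydroxy-3,7-bis(hydroxymethyl)-11-methyl-13-(2,6,6-trimethylcyclohex-1-en-1-yl)trideca-2,6,10-trienoic acid (present as its sodium salt; carboxyl cis to the 3-CH2OH) | CC1=C(CC/C(C)=C/CC/C(=C/C[C@@H](O)/C(CO)=C/C(=O)O)CO)C(C)(C)CCC1 | intermediate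
22 | 4-[(1R,3Z,7E)-1-hydroxy-4-(hydroxymethyl)-8-methyl-10-(2,6,6-trimethylcyclohex-1-en-1-yl)deca-3,7-dien-1-yl]furan-2(5H)-one | CC1=C(CC/C(C)=C/CC/C(=C/C[C@@H](O)C2=CC(=O)OC2)CO)C(C)(C)CCC1 | target

**Step count and risks**

Total step count: 10. Longest linear sequence: 8 steps (steps 2, 4, 5, 6, 7, 8, 9 and 10, from furan-3-carbaldehyde).

Steps most likely to fail:

1. Step 7. What may go wrong: beta-hydride elimination of the alkylpalladium intermediate to a diene, competing methyl transfer from aluminium or zinc, or Lewis-acid-induced ionisation of the furfuryl-type C–O bond of the lactone at 80 °C. Fallback: the polarity of the partners is reversed and the union is run as a two-component Negishi coupling. It sets out from 3 and 13. Alane 14, made as in the main route, is quenched with I2 to give the vinyl iodide 2-[(E)-4-iodo-3-methylbut-3-en-1-yl]-1,3,3-trimethylcyclohex-1-ene F1. Bromide 13 is converted by zinc insertion (Zn dust, LiCl, THF, 50 °C) into the alkylzinc reagent bromo{2-[(R)-6-(furan-3-yl)-2-oxo-5,6-dihydro-2H-pyran-3-yl]ethyl}zinc F2. F1 and F2 are coupled with PdCl2(dppf) in THF at rt, where transmetalation of the alkylzinc to the alkenylpalladium iodide is followed by fast reductive elimination, and the route is rejoined at 16.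

2. Step 9. What may go wrong: loss of chemoselectivity through ene reaction of singlet oxygen at the tetrasubstituted ring olefin or the trisubstituted olefins, and imperfect regiocontrol in the base-induced opening of the endoperoxide. Fallback: the furan is oxidised before the left half and its electron-rich olefins are attached. It sets out from 13. Reduction with i-Bu2AlH gives the bromo diol (2Z,5R)-2-(2-bromoethyl)-5-(furan-3-yl)pent-2-ene-1,5-diol F3, and t-BuMe2SiCl/imidazole gives the bis-silyl ether F4. Photooxygenation under the conditions of step 9 gives the 5-hydroxybutenolide F5, and NaBH4 followed by acid gives the butenolide bromide F6. F6 then takes the place of 13 in the three-component union with 3 and AlMe3 to give the bis-silyl ether of the target F7, and HF·pyridine in THF removes both silyl groups, rejoining the route at 22.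

3. Step 6. What may go wrong: acid- or bromophosphonium-induced damage to the furan ring and incomplete exchange of the silyl ether. Fallback: the electrophile class is changed from bromide to sulfonate. It sets out from 12. HF·pyridine in THF gives the alcohol (R)-6-(furan-3-yl)-3-(2-hydroxyethyl)-5,6-dihydro-2H-pyran-2-one F8, which is tosylated at once (TsCl, pyridine, 0 °C) to forestall translactonisation, giving 2-[(R)-6-(furan-3-yl)-2-oxo-5,6-dihydro-2H-pyran-3-yl]ethyl 4-methylbenzenesulfonate F9. Primary tosylates undergo the same Pd2(dba)3/P(c-C5H9)3 alkyl–alkenyl coupling, so F9 replaces 13 in the union with 3 and AlMe3 and the route is rejoined at 16.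

**Further compounds**

F1 | step 7 | 2-[(E)-4-iodo-3-methylbut-3-en-1-yl]-1,3,3-trimethylcyclohex-1-ene | CC1=C(CC/C(C)=C/I)C(C)(C)CCC1
F2 | step 7 | bromo{2-[(R)-6-(furan-3-yl)-2-oxo-5,6-dihydro-2H-pyran-3-yl]ethyl}zinc | O=C1O[C@@H](c2ccoc2)CC=C1CC[Zn]Br
F3 | step 9 | (2Z,5R)-2-(2-bromoethyl)-5-(furan-3-yl)pent-2-ene-1,5-diol | OC/C(CCBr)=C\C[C@@H](O)c1ccoc1
F4 | step 9 | (2Z,5R)-2-(2-bromoethyl)-1,5-bis[(tert-butyldimethylsilyl)oxy]-5-(furan-3-yl)pent-2-ene | CC(C)(C)[Si](C)(C)OC/C(CCBr)=C\C[C@@H](O[Si](C)(C)C(C)(C)C)c1ccoc1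
F5 | step 9 | 4-[(1R,3Z)-4-(2-bromoethyl)-1,5-bis[(tert-butyldimethylsilyl)oxy]pent-3-en-1-yl]-5-hydroxyfuran-2(5H)-one | CC(C)(C)[Si](C)(C)OC/C(CCBr)=C\C[C@@H](O[Si](C)(C)C(C)(C)C)C1=CC(=O)OC1O
F6 | step 9 | 4-[(1R,3Z)-4-(2-bromoethyl)-1,5-bis[(tert-butyldimethylsilyl)oxy]pent-3-en-1-yl]furan-2(5H)-one | CC(C)(C)[Si](C)(C)OC/C(CCBr)=C\C[C@@H](O[Si](C)(C)C(C)(C)C)C1=CC(=O)OC1
F7 | step 9 | 4-[(1R,3Z,7E)-1-[(tert-butyldimethylsilyl)oxy]-4-{[(tert-butyldimethylsilyl)oxy]methyl}-8-methyl-10-(2,6,6-trimethylcyclohex-1-en-1-yl)deca-3,7-dien-1-yl]furan-2(5H)-one | CC1=C(CC/C(C)=C/CC/C(=C/C[C@@H](O[Si](C)(C)C(C)(C)C)C2=CC(=O)OC2)CO[Si](C)(C)C(C)(C)C)C(C)(C)CCC1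
F8 | step 6 | (R)-6-(furan-3-yl)-3-(2-hydroxyethyl)-5,6-dihydro-2H-pyran-2-one | O=C1O[C@@H](c2ccoc2)CC=C1CCO
F9 | step 6 | 2-[(R)-6-(furan-3-yl)-2-oxo-5,6-dihydro-2H-pyran-3-yl]ethyl 4-methylbenzenesulfonate | O=C1O[C@@H](c2ccoc2)CC=C1CCOS(=O)(=O)c1ccc(C)cc1
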